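**Retrosynthetic overview**
1. β-Collatolic acid ⇒ its tribenzyl-protected form; the key disconnection is the diaryl ether C–O bond between O-8 of the isocoumarin (ring B) and the ring A carbon that lies between the 4-oxygen and the 2-oxoheptyl arm.
2. That C–O bond is made by a one-flask C–H aryloxylation of the ring A keto ester with the ring B phenol, through a diaryliodonium salt that carries a non-transferring 2,4,6-trimethoxyphenyl group (new method).
3. Both 2-oxoheptyl arms come from lateral lithiation of an orsellinate ester and acylation with the hexanoic Weinreb amide.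
4. Ring order: both benzene rings are bought as orsellinate units. The pyranone of ring B is closed first (enol lactonisation) and its 8-OH unmasked. Ring A's arm stays open as a keto benzyl ester, so no ring is formed after the coupling.

Assumption: the target SMILES has no stereocentre and the diaryl ether axis rotates freely, so the compound is achiral and the constitution alone defines it; ring A is made as the open keto acid drawn.

**Step 1**
Reactants: 1 methyl 2,4-dimethoxy-6-methylbenzoate; 2 N-methoxy-N-methylhexanamide
Product: 4 6,8-dimethoxy-3-pentyl-1H-isochromen-1-one, via keto ester 3 (not isolated)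
Conditions: LiN(iPr)2 (1.3 equiv), THF, −78 °C; 2 (1.3 equiv), −78 → 0 °C; 1 M HCl; crude 3: TsOH·H2O (0.2 equiv), PhMe, reflux, Dean–Stark
Reagents that add atoms: N-methoxy-N-methylhexanamide (compound 2), CCCCCC(=O)N(C)OC
Why: Lateral (benzylic) lithiation of the ortho-toluate gives an ester-stabilised anion that is acylated once by the Weinreb amide (Weinreb ketone synthesis), and acid-catalysed enol lactonisation of the resulting 2-(2-oxoalkyl)benzoate with loss of methanol closes the pyranone of ring B; no stereocentre is formed.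

**Step 2**
Reactants: 4 6,8-dimethoxy-3-pentyl-1H-isochromen-1-one
Product: 5 8-hydroxy-6-methoxy-3-pentyl-1H-isochromen-1-one
Conditions: BCl3 (1.5 equiv), CH2Cl2, −78 → 0 °C; H2O
Reagents that add atoms: none
Why: Chelation-controlled Lewis-acid O-demethylation: BCl3 bridges the lactone carbonyl and the peri 8-methoxy oxygen and cleaves only that ether, leaving the 6-methoxy group and the enol lactone untouched.

**Step 3**
Reactants: 6 2,4-dihydroxy-6-methylbenzoic acid (orsellinic acid); 7 benzyl bromide
Product: 8 benzyl 2,4-bis(benzyloxy)-6-methylbenzoate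
Conditions: BnBr (3.3 equiv), K2CO3 (4 equiv), DMF, rt → 60 °C
Reagents that add atoms: benzyl bromide (compound 7), BrCc1ccccc1
Why: Williamson-type O-alkylation of the carboxylate and both phenoxides (the hydrogen-bonded 2-OH needs the warming) puts on three benzyl groups that can later be removed together under neutral conditions.

**Step 4**
Reactants: 8 benzyl 2,4-bis(benzyloxy)-6-methylbenzoate; 2 N-methoxy-N-methylhexanamide
Product: 9 benzyl 2,4-bis(benzyloxy)-6-(2-oxoheptyl)benzoate
Conditions: LiN(iPr)2 (1.3 equiv), THF, −78 °C, 20 min; 2 (1.5 equiv), −78 → −20 °C; 1 M HCl, 0 °C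
Reagents that add atoms: N-methoxy-N-methylhexanamide (compound 2), CCCCCC(=O)N(C)OC
Why: Same lateral lithiation and Weinreb ketone synthesis as in step 1; at −78 °C the hindered amide base removes the ring-methyl proton faster than it attacks the benzyl ester or the ether CH2 groups, and the chelated tetrahedral adduct prevents over-addition.

**Step 5**
Reactants: 9 benzyl 2,4-bis(benzyloxy)-6-(2-oxoheptyl)benzoate; 5 8-hydroxy-6-methoxy-3-pentyl-1H-isochromen-1-one; 10 2-iodo-1,3,5-trimethoxybenzene (auxiliary, recovered)
Product: 13 benzyl 4,6-bis(benzyloxy)-3-[(6-methoxy-1-oxo-3-pentyl-1H-isochromen-8-yl)oxy]-2-(2-oxoheptyl)benzoate, via 2-(diacetoxyiodo)-1,3,5-trimethoxybenzene 11 (not isolated), via diaryliodonium triflate 12 (not isolated)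
Conditions: 10 (1.0 equiv), CH3CO3H (1.0 equiv, in AcOH), CH2Cl2, 0 °C → rt; then TfOH (1.0 equiv), 9 (1.05 equiv), CH2Cl2/(CF3)2CHOH 9:1, −40 → 0 °C; volatiles off; then 5 (1.0 equiv), K2CO3 (1.5 equiv), MeCN, 0 °C → rt
Reagents that add atoms: none
Why: Proposed new method: a net dehydrogenative C–H/O–H cross-coupling that forms the diaryl ether C–O bond; the trivalent-iodine reagent 11, ionised by TfOH, attacks 9 by SEAr at its only CH that is para to an alkoxy group (the carbon between the 4-benzyloxy group and the 2-oxoheptyl arm; the other free CH sits between two benzyloxy groups and has no para donor) to give iodonium salt 12, the phenoxide of 5 then exchanges onto iodine and reductive ligand coupling passes the less electron-rich, ester-bearing ring A aryl to oxygen while the very electron-rich trimethoxyphenyl group leaves as recovered 10, all at or below room temperature with only carbonate as base so that the hindered ether should form without enolising the neighbouring ketone; the closest known reactions are the acid-promoted condensation of (diacetoxyiodo)arenes with electron-rich arenes to diaryliodonium salts and the metal-free O-arylation of phenols with aryl(trimethoxyphenyl)iodonium salts, here with the roles reversed (the auxiliary sits on the iodane and the valuable arene is the C–H partner); no stereocentre is formed.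

**Step 6**
Reactants: 13 benzyl 4,6-bis(benzyloxy)-3-[(6-methoxy-1-oxo-3-pentyl-1H-isochromen-8-yl)oxy]-2-(2-oxoheptyl)benzoate
Product: 14 β-collatolic acid (4,6-dihydroxy-3-[(6-methoxy-1-oxo-3-pentyl-1H-isochromen-8-yl)oxy]-2-(2-oxoheptyl)benzoic acid)
Conditions: H2 (1 atm), 10% Pd/C, EtOAc, rt, stopped after uptake of 3 equiv H2
Reagents that add atoms: none
Why: Catalytic hydrogenolysis cleaves the benzyl ester and both aryl benzyl ethers under neutral conditions, so no base opens the enol lactone of ring B and no dehydrating acid closes ring A to a second isocoumarin; the ketone and the lactone C3=C4 bond react far more slowly, and no stereocentre is involved.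

**Compound list**
1 | methyl 2,4-dimethoxy-6-methylbenzoate | COC(=O)c1c(C)cc(OC)cc1OC | starting material
2 | N-methoxy-N-methylhexanamide | CCCCCC(=O)N(C)OC | starting material
3 | methyl 2,4-dimethoxy-6-(2-oxoheptyl)benzoate | CCCCCC(=O)Cc1cc(OC)cc(OC)c1C(=O)OC | intermediate
4 | 6,8-dimethoxy-3-pentyl-1H-isochromen-1-one | CCCCCc1cc2cc(OC)cc(OC)c2c(=O)o1 | intermediate
5 | 8-hydroxy-6-methoxy-3-pentyl-1H-isochromen-1-one | CCCCCc1cc2cc(OC)cc(O)c2c(=O)o1 | intermediate
6 | 2,4-dihydroxy-6-methylbenzoic acid (orsellinic acid) | Cc1cc(O)cc(O)c1C(=O)O | starting material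
7 | benzyl bromide | BrCc1ccccc1 | starting material
8 | benzyl 2,4-bis(benzyloxy)-6-methylbenzoate | Cc1cc(OCc2ccccc2)cc(OCc2ccccc2)c1C(=O)OCc1ccccc1 | intermediate
9 | benzyl 2,4-bis(benzyloxy)-6-(2-oxoheptyl)benzoate | CCCCCC(=O)Cc1cc(OCc2ccccc2)cc(OCc2ccccc2)c1C(=O)OCc1ccccc1 | intermediate
10 | 2-iodo-1,3,5-trimethoxybenzene | COc1cc(OC)c(I)c(OC)c1 | starting material
11 | 2-(diacetoxyiodo)-1,3,5-trimethoxybenzene | COc1cc(OC)c(I(OC(C)=O)OC(C)=O)c(OC)c1 | intermediate
12 | {4,6-bis(benzyloxy)-3-[(benzyloxy)carbonyl]-2-(2-oxoheptyl)phenyl}(2,4,6-trimethoxyphenyl)iodonium trifluoromethanesulfonate | CCCCCC(=O)Cc1c([I+]c2c(OC)cc(OC)cc2OC)c(OCc2ccccc2)cc(OCc2ccccc2)c1C(=O)OCc1ccccc1.[O-]S(=O)(=O)C(F)(F)F | intermediate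
13 | benzyl 4,6-bis(benzyloxy)-3-[(6-methoxy-1-oxo-3-pentyl-1H-isochromen-8-yl)oxy]-2-(2-oxoheptyl)benzoate | CCCCCC(=O)Cc1c(Oc2cc(OC)cc3cc(CCCCC)oc(=O)c23)c(OCc2ccccc2)cc(OCc2ccccc2)c1C(=O)OCc1ccccc1 | intermediate
14 | β-collatolic acid | CCCCCC(=O)Cc1c(Oc2cc(OC)cc3cc(CCCCC)oc(=O)c23)c(O)cc(O)c1C(=O)O | target

**Totals**
Total step count: 6. Longest linear sequence: 4 steps (6 → 8 → 9 → 13 → 14; the branch 1 → 4 → 5 → 13 → 14 is equally long).

**Three steps most likely to fail**

Step 5 (the new C–H aryloxylation). The iodane may oxidise the enolisable ketone instead of the ring, the wrong aryl group may be passed to oxygen, or the ketone enolate may close onto the iodonium carbon to give a benzofuran. The fallback uses known chemistry, sets out from 9 and comes back at 13. The ketone is first masked, because a free ketone ortho to a halide would itself cyclise under copper and base. Compound 9 is treated with 1,2-bis(trimethylsilyloxy)ethane and catalytic TMSOTf in CH2Cl2 at −78 °C to give the dioxolane benzyl 2,4-bis(benzyloxy)-6-[(2-pentyl-1,3-dioxolan-2-yl)methyl]benzoate F1. N-Iodosuccinimide in MeCN then iodinates the same activated ring position to give benzyl 4,6-bis(benzyloxy)-3-iodo-2-[(2-pentyl-1,3-dioxolan-2-yl)methyl]benzoate F2. An Ullmann-type coupling of F2 with 5 (CuI, N,N-dimethylglycine, Cs2CO3, dioxane, 100 °C) gives benzyl 4,6-bis(benzyloxy)-3-[(6-methoxy-1-oxo-3-pentyl-1H-isochromen-8-yl)oxy]-2-[(2-pentyl-1,3-dioxolan-2-yl)methyl]benzoate F3. Brief treatment with 1 M HCl in THF at room temperature removes the ketal and returns 13.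

Step 4 (lateral acylation of a benzyl ester). The benzylic anion may condense with the benzyl ester of a second molecule. The fallback avoids any carbanion next to a benzyl ester; it sets out from 4 and comes back at 9. BBr3 in CH2Cl2 (−78 °C → rt) removes both methyl ethers of 4 to give 6,8-dihydroxy-3-pentyl-1H-isochromen-1-one F4. BnBr and K2CO3 in DMF at 60 °C give 6,8-bis(benzyloxy)-3-pentyl-1H-isochromen-1-one F5. One equivalent of NaOCH2Ph in THF at 0 °C opens the enol lactone by alcoholysis, the enolate being the leaving group, and a cold acidic quench gives 9.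

Step 6 (hydrogenolysis). The lactone C3=C4 bond of ring B may be reduced before the last benzyl group is gone. The fallback changes from hydrogenolysis to Lewis-acid dealkylation; it sets out from 13 and comes back at 14. BCl3 with pentamethylbenzene as benzyl-cation trap in CH2Cl2 (−78 → −20 °C) cleaves the two benzyl ethers and the benzyl ester, while the non-chelated 6-methoxy group, the lactone and the ketone are left alone. No new compound is made on this way (F0).

**Further compounds**
F1 | step 5 | benzyl 2,4-bis(benzyloxy)-6-[(2-pentyl-1,3-dioxolan-2-yl)methyl]benzoate | CCCCCC1(Cc2cc(OCc3ccccc3)cc(OCc3ccccc3)c2C(=O)OCc2ccccc2)OCCO1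
F2 | step 5 | benzyl 4,6-bis(benzyloxy)-3-iodo-2-[(2-pentyl-1,3-dioxolan-2-yl)methyl]benzoate | CCCCCC1(Cc2c(I)c(OCc3ccccc3)cc(OCc3ccccc3)c2C(=O)OCc2ccccc2)OCCO1
F3 | step 5 | benzyl 4,6-bis(benzyloxy)-3-[(6-methoxy-1-oxo-3-pentyl-1H-isochromen-8-yl)oxy]-2-[(2-pentyl-1,3-dioxolan-2-yl)methyl]benzoate | CCCCCC1(Cc2c(Oc3cc(OC)cc4cc(CCCCC)oc(=O)c34)c(OCc3ccccc3)cc(OCc3ccccc3)c2C(=O)OCc2ccccc2)OCCO1
F4 | step 4 | 6,8-dihydroxy-3-pentyl-1H-isochromen-1-one | CCCCCc1cc2cc(O)cc(O)c2c(=O)o1
F5 | step 4 | 6,8-bis(benzyloxy)-3-pentyl-1H-isochromen-1-one | CCCCCc1cc2cc(OCc3ccccc3)cc(OCc3ccccc3)c2c(=O)o1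
F0 | step 6 | none | none
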